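**Start here.** Read the level first.

the same everywhere: starting material 16 mM; free catalyst 2.5 mol%; impurity 0.56 mM; temperature 80 °C
- green: second substrate 2 equiv; the very flask that is asked about, followed so far
- red: second substrate 3 equiv; run made earlier
- flask: second substrate 2.00 equiv; time 2.5 h

| run | time / min | target / % | starting material / % |
|---|---|---|---|
| green | 20.0 | 7.0 | 92.8 |
| green | 50.0 | 8.7 | 90.9 |
| green | 90.0 | 9.2 | 91.6 |
| green | 150 | 8.8 | 91.3 |
| red | 2.50 | 2.2 | 96.9 |
| red | 6.00 | 4.3 | 95.1 |
| red | 12.0 | 6.3 | 94.8 |
| red | 30.0 | 8.2 | 92.2 |

(each reading ± 0.5 percentage points)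

- gamma: at 2.5 h raise the temperature by 10 K, then wait 2.5 h
- eta: at 2.5 h add free catalyst, 50.0% of the amount charged, then wait 2.5 h
- theta: change nothing and wait 2.5 h more
- zeta: at 2.5 h add starting material, 50.0% of the amount charged, then wait 2.5 h

1. target, in percent of the starting material first charged, at 2.5 h
2. what to do for the largest gain in target; "none" if nothing gains more than 2 percentage points (gamma / eta / theta / zeta / none)
3. target present, in percent of the starting material first charged, after eta
4. target present, in percent of the starting material first charged, after zeta

- additions leave the volume as it is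
- a reading or a percentage of target counts all its forms, free or not
- the earlier runs do not show what temperature does; that part of a forecast is a guess

**The curve.** In the red run, target starts at 0.141 mM min⁻¹, which is 0.352 min⁻¹ per catalyst charged. That slope is a reading, and red has more second substrate than the green flask. The green flask bends between 20.0 min and 50.0 min. It then holds at about 8.90%, or 3.56 target per catalyst charged. Starting material is still 91.3% at 150 min, far more than target, so the green flask has not run out of it.

**The margin.** The green flask was charged with 0.400 mM of catalyst and 0.56 mM of impurity. My reckoning supposes that the impurity is a stoichiometric poison, taking one catalyst for good. Call [impurity] charged minus [free catalyst] charged the impurity margin. Here it is 0.160 mM, and it is positive, so I expect impurity to outlast the catalyst. Then I expect the level to stand at 2.5 h, and waiting or more starting material should add nothing. For heat that is a guess.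

**Second round.** Now put that answer back in. Eta adds 0.200 mM of catalyst, more than the margin. By my reckoning, the margin's worth of catalyst should die after making 0.570 mM of target. I let the surplus, 0.0400 mM, turn over for 2.5 h at the rate read from the red run, which gives an estimated 2.11 mM. My figure after eta is therefore 25.7%.

**The forecast.** It gives 9% now, chooses eta, and puts eta at 13.4% (11.5% to 14.5%) and zeta at 9.2%. Its ground is this: “A fixed yield per catalyst instead points to death per turnover”. My eta figure is higher than its figure.

**The flask.** It holds 8.92% at 2.5 h. The best choice is eta, which gives 33.4%, while zeta gives 8.92%.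

    starting material + free catalyst ⇌ catalyst intermediate A (K = 980 M⁻¹, k = 45.0 M⁻¹ s⁻¹, Ea = 54.0 kJ mol⁻¹, ΔH = −10.0 kJ mol⁻¹)
    catalyst intermediate B → free catalyst + second product (k = 0.270 s⁻¹, Ea = 83.0 kJ mol⁻¹)
    free catalyst + target ⇌ idle complex, settled at all times (K = 65.0 M⁻¹, ΔH = −44.0 kJ mol⁻¹)
    free catalyst + impurity → spent catalyst (k = 85.0 M⁻¹ s⁻¹, Ea = 58.0 kJ mol⁻¹)
    catalyst intermediate A → free catalyst + target (k = 0.00760 s⁻¹, Ea = 91.0 kJ mol⁻¹)
    2 free catalyst ⇌ resting dimer, settled at all times (K = 4300 M⁻¹, ΔH = −45.0 kJ mol⁻¹)
    second substrate + free catalyst ⇌ catalyst intermediate B (K = 62.0 M⁻¹, k = 1.90 M⁻¹ s⁻¹, Ea = 49.0 kJ mol⁻¹, ΔH = −22.0 kJ mol⁻¹)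
    (constants at 80 °C)

**Margin again.** The flask after eta stands above both figures. At 150 min, impurity is 29% of its charge, and the margin is 28.6% of that charge. The neighbour with 4.2 mol% of catalyst has a margin of −0.112 mM. At 150 min its impurity stands at 0% and its target at 52.2%.

(The numbers in the tables were computed on assumed constants, noise included.)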